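**Retrosynthetic overview**
1. Target 15 ⇐ 14 by cross-metathesis (allyl → prenyl, last step); 14 ⇐ 13 by face-selective epoxidation of the ring olefin (oxirane, second ring formed).
2. 13 ⇐ 10 by a singlet-oxygen ene transposition (C3–O, olefin moved to C4=C5) and acylation; 10 ⇐ 9 by Mitsunobu inversion with angelic acid.
3. 9 ⇐ 8: the cyclohexene is closed as in bisabolane biogenesis, by attack of the central trisubstituted olefin of a (2Z,6E) chain on C1 with loss of a C14 proton (7(14)-methylene); C1 is an aldehyde so its oxygen is kept (asymmetric carbonyl-ene; carbocycle, first ring formed).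
4. 8 ⇐ neryl acetate 1 by Riley oxidation and Brown allylation (sets C8).

Assumption and locants: /C(C)=C\C is read as (Z)-2-methylbut-2-enoate (angelate); ring C1 carries the side chain, C2 and C3 the angelates, C4(Me)–C5 the oxirane, C6 is CH2; side chain C7(=C14H2)–C8(OAc)–C9–C10=C11; β is the face of the C1 side chain.

**Step 1**
Reactants: 1 neryl acetate
Product: 3 (2Z,6E)-3,7-dimethyl-8-oxoocta-2,6-dien-1-yl acetate, via 8-hydroxyneryl acetate 2 (not isolated)
Conditions: SeO2 (1.1 equiv), 1,4-dioxane, 80 °C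
Reagents that add atoms: selenium dioxide, O=[Se]=O
Why: Riley allylic oxidation (ene reaction then [2,3]-sigmatropic shift) attacks the (E)-methyl group of the electron-richer distal olefin and runs on to the (E)-enal, the proximal olefin being deactivated by its allylic acetate.

**Step 2**
Reactants: 3 (2Z,6E)-3,7-dimethyl-8-oxoocta-2,6-dien-1-yl acetate
Product: 6 (2Z,6E,8S)-3,7-dimethylundeca-2,6,10-triene-1,8-diol, via borinate ester 4 (not isolated), via hydroxy acetate 5 (not isolated)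
Conditions: (−)-Ipc2B(allyl), Et2O, −78 °C; then 3 M NaOH, 30% H2O2, MeOH, 0 °C to rt
Reagents that add atoms: (−)-B-allyldiisopinocampheylborane, C=CCB([C@@H]1C[C@@H]2C[C@H]([C@H]1C)C2(C)C)[C@@H]1C[C@@H]2C[C@H]([C@H]1C)C2(C)C
Why: Brown allylboration through a chair Zimmerman–Traxler transition state delivers allyl to the Si face of the enal (reagent control, sets 8S), and the alkaline peroxide work-up oxidises the borinate and saponifies the primary acetate in the same flask.

**Step 3**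
Reactants: 6 (2Z,6E,8S)-3,7-dimethylundeca-2,6,10-triene-1,8-diol
Product: 7 (2Z,6E,8S)-8-hydroxy-3,7-dimethylundeca-2,6,10-trienal
Conditions: Cu(MeCN)4OTf (5 mol%), 2,2'-bipyridine, TEMPO, N-methylimidazole, air, MeCN, rt
Reagents that add atoms: none
Why: Stahl-type copper/TEMPO aerobic oxidation takes the primary allylic alcohol selectively over the secondary one and does not isomerise the (2Z)-enal.

**Step 4**
Reactants: 7 (2Z,6E,8S)-8-hydroxy-3,7-dimethylundeca-2,6,10-trienal
Product: 8 (2Z,6E,8S)-8-acetoxy-3,7-dimethylundeca-2,6,10-trienal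
Conditions: Ac2O, pyridine, CH2Cl2, 0 °C to rt
Reagents that add atoms: acetic anhydride, CC(=O)OC(C)=O
Why: Simple O-acetylation of the only hydroxyl group, run without a nucleophilic catalyst so that the (Z)-enal is not isomerised.

**Step 5**
Reactants: 8 (2Z,6E,8S)-8-acetoxy-3,7-dimethylundeca-2,6,10-trienal
Product: 9 (3S)-2-[(1S,2R)-2-hydroxy-4-methylcyclohex-3-en-1-yl]hexa-1,5-dien-3-yl acetate (trans ring, C2–OH α)
Conditions: IDPi [imidodiphosphorimidate Brønsted acid from two homochiral 3,3'-bis(3,5-bis(trifluoromethyl)phenyl)-BINOL units, N-triflyl] (5 mol%, the antipode that gives 9), 5 Å MS, CH2Cl2, −20 °C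
Reagents that add atoms: none
Why: Proposed new method: the confined chiral acid protonates the (Z)-enal, the C6=C7 olefin attacks C1 in a chair-like transition state with O and the side chain pseudo-equatorial (trans-1,2), and the catalyst anion takes a proton from the C7 methyl to give the 7(14)-methylene, the C8–H being geminal to OAc, held in the olefin plane and inductively deactivated; the closest known reaction is the imidodiphosphorimidate-catalysed carbonyl-ene cyclisation of neral to (1R,6S)-trans-isopiperitenol, and the catalyst used here is expected to override the remote C8 centre.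

**Step 6**
Reactants: 9 (3S)-2-[(1S,2R)-2-hydroxy-4-methylcyclohex-3-en-1-yl]hexa-1,5-dien-3-yl acetate
Product: 10 (1S,6S)-6-[(3S)-3-acetoxyhexa-1,5-dien-2-yl]-3-methylcyclohex-2-en-1-yl (2Z)-2-methylbut-2-enoate (C2–OAng β, cis to the side chain)
Conditions: angelic acid, PPh3, DIAD, toluene, 0 °C to rt
Reagents that add atoms: angelic acid, C/C=C(/C)C(=O)O
Why: Mitsunobu reaction: SN2 displacement of the oxyphosphonium of the pseudo-equatorial allylic alcohol by angelate inverts C2 to the required β (cis) ester and installs the first angelate under base-free conditions that do not isomerise it to tiglate.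

**Step 7**
Reactants: 10 (1S,6S)-6-[(3S)-3-acetoxyhexa-1,5-dien-2-yl]-3-methylcyclohex-2-en-1-yl (2Z)-2-methylbut-2-enoate
Product: 12 (1R,2R,6S)-6-[(3S)-3-acetoxyhexa-1,5-dien-2-yl]-2-hydroxy-3-methylcyclohex-3-en-1-yl (2Z)-2-methylbut-2-enoate, via allylic hydroperoxide 11 (not isolated)
Conditions: O2, hν (white LED), meso-tetraphenylporphyrin (1 mol%), CH2Cl2, 0 °C; then PPh3
Reagents that add atoms: oxygen, O=O
Why: Schenck ene reaction: singlet oxygen attacks the trisubstituted ring olefin (the only electron-rich one) on the α face, anti to the pseudo-axial C2 angelate, bonds to C3 and removes the pseudo-axial α-hydrogen at C5, giving the 3α-hydroperoxide with the olefin at C4=C5 (the exocyclic-methylene isomer is the expected separable by-product), and PPh3 reduces O–O with retention.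

**Step 8**
Reactants: 12 (1R,2R,6S)-6-[(3S)-3-acetoxyhexa-1,5-dien-2-yl]-2-hydroxy-3-methylcyclohex-3-en-1-yl (2Z)-2-methylbut-2-enoate
Product: 13 (1R,2R,6S)-6-[(3S)-3-acetoxyhexa-1,5-dien-2-yl]-3-methylcyclohex-3-ene-1,2-diyl bis[(2Z)-2-methylbut-2-enoate]
Conditions: angelic acid, 2,4,6-Cl3C6H2COCl, Et3N, toluene, rt; then 12, 80 °C
Reagents that add atoms: angelic acid, C/C=C(/C)C(=O)O
Why: Yamaguchi esterification through the mixed anhydride acylates the hindered pseudo-axial allylic alcohol with retention and without a nucleophilic catalyst, so the (Z)-geometry of both angelates is kept.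

**Step 9**
Reactants: 13 (1R,2R,6S)-6-[(3S)-3-acetoxyhexa-1,5-dien-2-yl]-3-methylcyclohex-3-ene-1,2-diyl bis[(2Z)-2-methylbut-2-enoate]
Product: 14 (1S,2S,3R,4S,6S)-4-[(3S)-3-acetoxyhexa-1,5-dien-2-yl]-1-methyl-7-oxabicyclo[4.1.0]heptane-2,3-diyl bis[(2Z)-2-methylbut-2-enoate]
Conditions: mCPBA (1.05 equiv), NaHCO3, CH2Cl2, 0 °C
Reagents that add atoms: 3-chloroperoxybenzoic acid, OOC(=O)c1cccc(Cl)c1
Why: Prilezhaev epoxidation picks the only trisubstituted olefin (the 1,1-disubstituted, terminal and angelate olefins are slower) and attacks the β face, anti to the adjacent pseudo-axial C3 angelate, setting C4 and C5.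

**Step 10**
Reactants: 14 (1S,2S,3R,4S,6S)-4-[(3S)-3-acetoxyhexa-1,5-dien-2-yl]-1-methyl-7-oxabicyclo[4.1.0]heptane-2,3-diyl bis[(2Z)-2-methylbut-2-enoate]
Product: 15 (1S,2S,3R,4S,6S)-4-[(3S)-3-acetoxy-6-methylhepta-1,5-dien-2-yl]-1-methyl-7-oxabicyclo[4.1.0]heptane-2,3-diyl bis[(2Z)-2-methylbut-2-enoate] (target)
Conditions: 2-methyl-2-butene (large excess), second-generation Grubbs catalyst (H2IMes)(PCy3)Cl2Ru=CHPh (5 mol%), CH2Cl2, 40 °C
Reagents that add atoms: 2-methyl-2-butene, CC=C(C)C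
Why: Olefin cross-metathesis converts only the monosubstituted terminal olefin into the trisubstituted prenyl olefin, the 1,1-disubstituted methylene and the angelate olefins being inert, and touches no stereocentre.

**Compound list**
1 | neryl acetate | CC(C)=CCC/C(C)=C\COC(C)=O | starting material
2 | (2Z,6E)-8-hydroxy-3,7-dimethylocta-2,6-dien-1-yl acetate (not isolated) | OC/C(C)=C/CC/C(C)=C\COC(C)=O | intermediate
3 | (2Z,6E)-3,7-dimethyl-8-oxoocta-2,6-dien-1-yl acetate | O=C/C(C)=C/CC/C(C)=C\COC(C)=O | intermediate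
4 | (2Z,6E,8S)-8-[bis(isopinocampheyl)boranyloxy]-3,7-dimethylundeca-2,6,10-trien-1-yl acetate (not isolated) | C=CC[C@H](OB([C@@H]1C[C@@H]2C[C@H]([C@H]1C)C2(C)C)[C@@H]1C[C@@H]2C[C@H]([C@H]1C)C2(C)C)/C(C)=C/CC/C(C)=C\COC(C)=O | intermediate
5 | (2Z,6E,8S)-8-hydroxy-3,7-dimethylundeca-2,6,10-trien-1-yl acetate (not isolated) | C=CC[C@H](O)/C(C)=C/CC/C(C)=C\COC(C)=O | intermediate
6 | (2Z,6E,8S)-3,7-dimethylundeca-2,6,10-triene-1,8-diol | C=CC[C@H](O)/C(C)=C/CC/C(C)=C\CO | intermediate
7 | (2Z,6E,8S)-8-hydroxy-3,7-dimethylundeca-2,6,10-trienal | C=CC[C@H](O)/C(C)=C/CC/C(C)=C\C=O | intermediate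
8 | (2Z,6E,8S)-8-acetoxy-3,7-dimethylundeca-2,6,10-trienal | C=CC[C@H](OC(C)=O)/C(C)=C/CC/C(C)=C\C=O | intermediate
9 | (3S)-2-[(1S,2R)-2-hydroxy-4-methylcyclohex-3-en-1-yl]hexa-1,5-dien-3-yl acetate | C=C([C@H](CC=C)OC(C)=O)[C@@H]1CCC(C)=C[C@H]1O | intermediate
10 | (1S,6S)-6-[(3S)-3-acetoxyhexa-1,5-dien-2-yl]-3-methylcyclohex-2-en-1-yl (2Z)-2-methylbut-2-enoate | C=C([C@H](CC=C)OC(C)=O)[C@@H]1CCC(C)=C[C@@H]1OC(=O)/C(C)=C\C | intermediate
11 | (1R,2R,6S)-6-[(3S)-3-acetoxyhexa-1,5-dien-2-yl]-2-hydroperoxy-3-methylcyclohex-3-en-1-yl (2Z)-2-methylbut-2-enoate (not isolated) | C=C([C@H](CC=C)OC(C)=O)[C@@H]1CC=C(C)[C@@H](OO)[C@@H]1OC(=O)/C(C)=C\C | intermediate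
12 | (1R,2R,6S)-6-[(3S)-3-acetoxyhexa-1,5-dien-2-yl]-2-hydroxy-3-methylcyclohex-3-en-1-yl (2Z)-2-methylbut-2-enoate | C=C([C@H](CC=C)OC(C)=O)[C@@H]1CC=C(C)[C@@H](O)[C@@H]1OC(=O)/C(C)=C\C | intermediate
13 | (1R,2R,6S)-6-[(3S)-3-acetoxyhexa-1,5-dien-2-yl]-3-methylcyclohex-3-ene-1,2-diyl bis[(2Z)-2-methylbut-2-enoate] | C=C([C@H](CC=C)OC(C)=O)[C@@H]1CC=C(C)[C@@H](OC(=O)/C(C)=C\C)[C@@H]1OC(=O)/C(C)=C\C | intermediate
14 | (1S,2S,3R,4S,6S)-4-[(3S)-3-acetoxyhexa-1,5-dien-2-yl]-1-methyl-7-oxabicyclo[4.1.0]heptane-2,3-diyl bis[(2Z)-2-methylbut-2-enoate] | C=C([C@H](CC=C)OC(C)=O)[C@@H]1C[C@@H]2O[C@]2(C)[C@@H](OC(=O)/C(C)=C\C)[C@@H]1OC(=O)/C(C)=C\C | intermediate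
15 | (1S,2S,3R,4S,6S)-4-[(3S)-3-acetoxy-6-methylhepta-1,5-dien-2-yl]-1-methyl-7-oxabicyclo[4.1.0]heptane-2,3-diyl bis[(2Z)-2-methylbut-2-enoate] | C=C([C@H](CC=C(C)C)OC(C)=O)[C@@H]1C[C@@H]2O[C@]2(C)[C@@H](OC(=O)/C(C)=C\C)[C@@H]1OC(=O)/C(C)=C\C | target

**Totals**
Total step count: 10. Longest linear sequence: 10 steps (from neryl acetate 1).

**Three steps most likely to fail**

Step 5 (cyclisation). The allylic acetate next to the reacting olefin lowers its nucleophilicity, competes for the acid and may ionise. The fallback sets out from 7 and comes back at 10. The C8 hydroxyl of 7 is silylated (TBSCl, imidazole, CH2Cl2) to the silyl ether enal F1, which has a more nucleophilic olefin and no basic carbonyl at C8. F1 is cyclised with the same chiral acid to the silyl-protected trans-cyclohexenol F2. Mitsunobu inversion with angelic acid gives the silyl ether angelate F3, HF·pyridine in THF frees the hydroxy angelate F4, and Ac2O/pyridine returns 10.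

Step 6 (Mitsunobu with angelic acid). SN2′ attack, elimination to the diene or incomplete inversion may dominate at this hindered allylic centre. The fallback sets out from 9 and comes back at 10. MnO2 in CH2Cl2 (neutral, no epimerisation at C1) oxidises 9 to the enone F5. LiBH(s-Bu)3 in THF at −78 °C attacks the carbonyl 1,2 from the equatorial side (the β-carbon is fully substituted) to give the cis-cyclohexenol F6 with the axial β-hydroxyl. Yamaguchi angeloylation with retention (angelic acid, 2,4,6-Cl3C6H2COCl, Et3N, toluene, 80 °C) then gives 10.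

Step 9 (epoxidation face). The axial C2 angelate on the β face may outweigh the pseudo-axial C3 angelate and turn the peracid to the α face. The fallback sets out from 13 and comes back at 14. NBS in THF/H2O at 0 °C forms the bromonium ion on that same, more accessible α face, and water opens it at the tertiary C4 from the β face to give the bromohydrin F7 (C4–OH β, C5–Br α). Ag2O in CH2Cl2 closes it by backside displacement of bromide to the β-epoxide 14, so the sequence inverts the facial outcome of the direct epoxidation.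

**Further compounds**
F1 | step 5 | (2Z,6E,8S)-8-(tert-butyldimethylsilyloxy)-3,7-dimethylundeca-2,6,10-trienal | C=CC[C@H](O[Si](C)(C)C(C)(C)C)/C(C)=C/CC/C(C)=C\C=O
F2 | step 5 | (1R,6S)-6-[(3S)-3-(tert-butyldimethylsilyloxy)hexa-1,5-dien-2-yl]-3-methylcyclohex-2-en-1-ol | C=C([C@H](CC=C)O[Si](C)(C)C(C)(C)C)[C@@H]1CCC(C)=C[C@H]1O
F3 | step 5 | (1S,6S)-6-[(3S)-3-(tert-butyldimethylsilyloxy)hexa-1,5-dien-2-yl]-3-methylcyclohex-2-en-1-yl (2Z)-2-methylbut-2-enoate | C=C([C@H](CC=C)O[Si](C)(C)C(C)(C)C)[C@@H]1CCC(C)=C[C@@H]1OC(=O)/C(C)=C\C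
F4 | step 5 | (1S,6S)-6-[(3S)-3-hydroxyhexa-1,5-dien-2-yl]-3-methylcyclohex-2-en-1-yl (2Z)-2-methylbut-2-enoate | C=C([C@H](CC=C)O)[C@@H]1CCC(C)=C[C@@H]1OC(=O)/C(C)=C\C
F5 | step 6 | (3S)-2-[(1S)-4-methyl-2-oxocyclohex-3-en-1-yl]hexa-1,5-dien-3-yl acetate | C=C([C@H](CC=C)OC(C)=O)[C@@H]1CCC(C)=CC1=O
F6 | step 6 | (3S)-2-[(1S,2S)-2-hydroxy-4-methylcyclohex-3-en-1-yl]hexa-1,5-dien-3-yl acetate | C=C([C@H](CC=C)OC(C)=O)[C@@H]1CCC(C)=C[C@@H]1O
F7 | step 9 | (1R,2S,3R,4R,6S)-6-[(3S)-3-acetoxyhexa-1,5-dien-2-yl]-4-bromo-3-hydroxy-3-methylcyclohexane-1,2-diyl bis[(2Z)-2-methylbut-2-enoate] | C=C([C@H](CC=C)OC(C)=O)[C@@H]1C[C@@H](Br)[C@](C)(O)[C@@H](OC(=O)/C(C)=C\C)[C@@H]1OC(=O)/C(C)=C\C
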